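The numbers in the tables were computed for substances that don't exist; the scatter is artificial.

The constant to find first is a first-order one. Assume X grows out of standing D, so that d[X]/dt = k[D], with k the inverse of a time constant. Then k for a run is its last X over the area under its D curve, taken by trapezoids from zero.

common to all: L 0.0050 M

| run | Q | E | temperature | remark | time |
|---|---|---|---|---|---|
| Monday's | 1.05 equiv | 1 equiv | 95 °C | run made earlier |  |
| Thursday's | 1.5 equiv | 1 equiv | 106 °C | run made earlier |  |
| Friday's | 2.3 equiv | 1 equiv | 95 °C | run made earlier |  |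
| teal | 1.05 equiv | 1.00 equiv |  | everything together at the start at 60 °C, warmed to 100 °C at 3.0 min | 4.0 min |
| blue | 1.05 equiv | 1.00 equiv (fed, over 3.0 min) |  | the addition at 60 °C, then warmed to 100 °C; the feed brings no volume worth counting | 4.0 min |
| red | 1.05 equiv (in portions, 4, over 3.0 min) | 1.00 equiv | 100 °C | first portion at the start, last at 3.0 min | 4.0 min |
| green | 1.05 equiv (fed, over 3.0 min) | 1.00 equiv | 100 °C | all else is in the flask from the start; the feed brings no volume worth counting | 4.0 min |
| grey | 1.05 equiv | 1.00 equiv | 100 °C | everything together at the start | 4.0 min |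

- Monday's (time / min: D / %, X / %): 0.200: 0, 0; 0.333: 3, 0; 0.667: 6, 1; 1.33: 5, 2; 2.50: 7, 1
- Thursday's (time / min: D / %, X / %): 0.333: 3, 1; 0.667: 6, 4; 1.00: 5, 2; 2.00: 9, 8; 4.00: 11, 25
- Friday's (time / min: D / %, X / %): 0.833: 9, 0; 1.50: 16, 0; 2.50: 20, 3; 3.00: 23, 13; 4.00: 28, 19

(readings scatter by 2 percentage points)

- given per volume of solution although it is solid: L
- at the start none of L is in solution

1. the flask with the highest share of D in D plus X ("all alike" if they lie within 1.5 percentage points) (teal / blue / red / green / grey / all alike)
2. share of D in D plus X at the end, teal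
3. share of D in D plus X at the end, blue
4. share of D in D plus X at the end, red
5. share of D in D plus X at the end, green
6. share of D in D plus X at the end, grey

Friday's run reads 0.286 min⁻¹ at 95 °C, and Thursday's reads 0.811 min⁻¹ at 106 °C, both with the scatter of the readings. That gap is 0.453 decades. Laid straight in temperature on the log scale, it gives 0.460 min⁻¹ at 100 °C, a time constant of 2.17 min, and 0.0105 min⁻¹ at 60 °C. Call the value at 100 °C the loss constant, the fraction of standing D that turns into X per minute.

Now let N be X over D at the end. The share of D, the selectivity, is one over one plus N. You bound it from below by letting D stand at its end level for the whole hot time, so N is k times that time. You bound it from above by a straight ramp from zero, which gives half that N.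

Grey, hot for 4.0 min, lies between 35.2% and 52.1%. Teal and blue are hot for 1.00 min. With the cold stretch added to the lower edge, they lie between 67.1% and 81.3%. Red and green share grey's lower edge, but fed Q may hold D behind the ramp, so their upper edge is unsafe. This reckoning is your own, and it puts teal and blue above grey, since their lower edge stands above grey's upper one. It cannot part those two, and without a safe upper edge for red and green it cannot place teal and blue above them.

The forecast names blue, on the ground that “Blue keeps Q free of E during the feed”. It gives teal 72%, blue 82%, red 32%, green 22% and grey 36%. Teal and grey sit inside the bracket, blue just over its upper edge, and red and green under their lower edge.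

    D → X (k = 0.00710 s⁻¹, Ea = 114 kJ mol⁻¹)
    Z + Q ⇌ D (K = 360 M⁻¹, k = 8.10 M⁻¹ s⁻¹, Ea = 47.0 kJ mol⁻¹, ΔH = −3.00 kJ mol⁻¹)
    L ⇌ Z, rate k3*(cs3 - [Z]) while solid is left; crystals form when [Z] > cs3 (solubility = 2.10 mM, k = 0.00900 s⁻¹)
    E + Q ⇌ J (K = 2000 M⁻¹, k = 39.0 M⁻¹ s⁻¹, Ea = 46.0 kJ mol⁻¹, ΔH = −49.0 kJ mol⁻¹)
    (constants at 100 °C)

The flasks put teal on top: teal 73.8%, blue 69.3%, red 59.0%, green 57.0%, grey 47.4%. At the warming, 3.00 min, D stood at 4.71% in teal and 9.70% in blue, and it ended at 8.81% and 9.61%. The loss constant times mean D times the hot time gives X of 3.11% for teal and 4.44% for blue. The flasks hold 3.13% and 4.25%.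

Take teal with 4.20 equiv of Q. The loss constant has no Q in it, so you carry the same bracket, 67.1% to 81.3%. That flask gives D 38.9%, X 16.5% and a share of 70.2%.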